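**Plan**

- Numbering: C1 (oxirane CH2), C2 (oxirane CH), C3 (C–Cl, CH3), C4 (CHBr), C5 (CH2), C6 (CHCl), C7 (C–Br, CH3), C8 (CH2Cl). The enabling feature is that C4–Br sits next to the quaternary C3–Cl and C2 is oxygenated, so C2, C3, C4 and one oxygen can be held as an oxetan-2-one ring whose C4–O bond bromide later replaces.
- Retrosynthetic cuts, in order: O–C1 (oxirane), C1–C2 (diazomethane carbon), C4–Br (lactone C4–O), C3–Cl (lactone enolate), C3–C4 together with O–C2 (aldol–lactonisation), C8–Cl, C6–Cl/C7–Br (bromochlorination), C6=C7 (olefination).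
- Forward order: the C4–C8 aldehyde is built first; the oxetan-2-one ring closes in step 10 and is opened in step 12; the oxirane ring closes last (step 16).
- Stereochemistry: C6/C7 from ligand-controlled anti bromochlorination of a Z-alkene; C4 from 1,3-induction by C6–Cl, then SN2 inversion by bromide; C3 from chlorination of the planar lactone enolate anti to the C4 chain; C2 from an oxazaborolidine reduction that the C3 chlorine reinforces.

Key step: step 10

Remark: the enantiomer of the Schiff-base ligand in step 4 is taken to be the one that gives the (2S,3S) bromochloride; both antipodes are accessible from D- or L-tert-leucine and the sense of induction is to be confirmed on the first run.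
Remark: 3-[(tert-butyldimethylsilyl)oxy]propan-1-ol is taken as a purchased material (otherwise one mono-silylation of propane-1,3-diol precedes step 1).

**Route**

Step 1
Reactants: 1 3-[(tert-butyldimethylsilyl)oxy]propan-1-ol
Product: 2 3-[(tert-butyldimethylsilyl)oxy]propanal
Conditions: 2,2,6,6-tetramethylpiperidin-1-oxyl (TEMPO, 10 mol %), PhI(OAc)2, CH2Cl2, rt
Reagents that add atoms: none
Why: oxoammonium-mediated alcohol oxidation stops cleanly at the aldehyde and leaves the silyl ether untouched.

Step 2
Reactants: 2 3-[(tert-butyldimethylsilyl)oxy]propanal; 3 methyl 2-[bis(2,2,2-trifluoroethoxy)phosphoryl]propanoate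
Product: 4 methyl (2Z)-5-[(tert-butyldimethylsilyl)oxy]-2-methylpent-2-enoate
Conditions: KN(SiMe3)2, 18-crown-6, THF, −78 °C
Reagents that add atoms: none
Why: in this Still–Gennari olefination the electron-poor trifluoroethyl phosphonate eliminates from the kinetically formed adduct under dissociating conditions, which should give the Z-trisubstituted enoate and thereby fix the C6=C7 geometry that the later anti addition translates into the C6/C7 relative configuration.

Step 3
Reactants: 4 methyl (2Z)-5-[(tert-butyldimethylsilyl)oxy]-2-methylpent-2-enoate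
Product: 5 (2Z)-5-[(tert-butyldimethylsilyl)oxy]-2-methylpent-2-en-1-ol
Conditions: iBu2AlH (2.2 equiv), CH2Cl2, −78 → 0 °C
Reagents that add atoms: none
Why: 1,2-reduction of the enoate by the aluminium hydride gives the allylic alcohol without touching the alkene geometry or the silyl ether.

Step 4
Reactants: 5 (2Z)-5-[(tert-butyldimethylsilyl)oxy]-2-methylpent-2-en-1-ol
Product: 6 (2S,3S)-2-bromo-5-[(tert-butyldimethylsilyl)oxy]-3-chloro-2-methylpentan-1-ol
Conditions: 2,4-di-tert-butyl-6-({[1-hydroxy-3,3-dimethyl-1,1-diphenylbutan-2-yl]imino}methyl)phenol (one enantiomer, 20 mol %), ClTi(OiPr)3 (1.1 equiv), NBS (1.05 equiv), hexanes, −20 °C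
Reagents that add atoms: N-bromosuccinimide, O=C1CCC(=O)N1Br; chlorotitanium triisopropoxide, CC(C)O[Ti](Cl)(OC(C)C)OC(C)C
Why: in this titanium-mediated enantioselective bromochlorination of an allylic alcohol the substrate binds titanium as its alkoxide, NBS forms the bromonium ion on the alkene face selected by the chiral ligand and titanium-bound chloride is delivered anti to the carbon distal to oxygen (C6), so the Z-alkene should give the (2S,3S) isomer with bromine on the tertiary C7 against the Markovnikov bias.

Step 5
Reactants: 6 (2S,3S)-2-bromo-5-[(tert-butyldimethylsilyl)oxy]-3-chloro-2-methylpentan-1-ol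
Product: 8 tert-butyl{[(3S,4S)-4-bromo-3,5-dichloro-4-methylpentyl]oxy}dimethylsilane, via triflate 7 (not isolated)
Conditions: Tf2O, pyridine, CH2Cl2, −78 °C; then Bu4NCl, −78 → 0 °C
Reagents that add atoms: tetrabutylammonium chloride, CCCC[N+](CCCC)(CCCC)CCCC.[Cl-]; trifluoromethanesulfonic anhydride, O=S(=O)(OS(=O)(=O)C(F)(F)F)C(F)(F)F (its atoms stay only in 7)
Why: sulfonate activation followed by SN2 displacement with chloride is used because a triflate is reactive enough to overcome the neopentyl retardation at C8 at low temperature, where the tertiary bromide and the silyl ether should survive and no stereocentre is touched.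

Step 6
Reactants: 8 tert-butyl{[(3S,4S)-4-bromo-3,5-dichloro-4-methylpentyl]oxy}dimethylsilane
Product: 9 (3S,4S)-4-bromo-3,5-dichloro-4-methylpentan-1-ol
Conditions: HF·pyridine, THF, 0 °C → rt
Reagents that add atoms: none
Why: desilylation with weakly acidic fluoride frees the C4 alcohol while avoiding the basic fluoride sources that could dehydrohalogenate the chain.

Step 7
Reactants: 9 (3S,4S)-4-bromo-3,5-dichloro-4-methylpentan-1-ol
Product: 10 (3S,4S)-4-bromo-3,5-dichloro-4-methylpentanal
Conditions: Dess–Martin periodinane, CH2Cl2, 0 °C → rt; used crude in step 10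
Reagents that add atoms: none
Why: the Dess–Martin oxidation is neutral to weakly acidic, so the β-chloro aldehyde should not lose HCl as it would under amine-based oxidations.

Step 8
Reactants: 11 propanoyl chloride; 12 pyridine-2-thiol
Product: 13 S-(pyridin-2-yl) propanethioate
Conditions: Et3N, CH2Cl2, 0 °C
Reagents that add atoms: none
Why: S-acylation of the thiol by the acid chloride with an amine as HCl scavenger is a standard thioester formation.

Step 9
Reactants: 13 S-(pyridin-2-yl) propanethioate
Product: 14 2-({(1E)-1-[(tert-butyldimethylsilyl)oxy]prop-1-en-1-yl}sulfanyl)pyridine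
Conditions: LiN(SiMe3)2, TBSCl, THF/DMF, −78 °C
Reagents that add atoms: tert-butyldimethylsilyl chloride, CC(C)(C)[Si](C)(C)Cl
Why: kinetic enolisation of the thioester with internal silyl quench gives the O-silyl ketene thioacetal, expected mainly as the E isomer, and its geometry is not critical because C3 is reset in step 11.

Step 10
Reactants: 10 (3S,4S)-4-bromo-3,5-dichloro-4-methylpentanal; 14 2-({(1E)-1-[(tert-butyldimethylsilyl)oxy]prop-1-en-1-yl}sulfanyl)pyridine
Product: 16 (3S,4S)-4-[(2S,3S)-3-bromo-2,4-dichloro-3-methylbutyl]-3-methyloxetan-2-one, via zinc aldolate 15 (not isolated)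
Conditions: ZnCl2 (2 equiv, fused), 14 (1.5 equiv), CH2Cl2, rt, 48 h
Reagents that add atoms: zinc chloride, Cl[Zn]Cl (its atoms stay only in 15)
Why: ZnCl2 activates aldehyde 10 for an open-transition-state Mukaiyama aldol with ketene acetal 14 (C3–C4 bond), and the zinc alkoxide of adduct 15 then attacks the still O-silylated thioester carbon (O–C2 bond) with loss of the silyl and thiopyridyl groups. The closest known reaction type is the tandem Mukaiyama aldol–lactonisation of thiopyridyl ketene acetals with aldehydes, which gives trans β-lactones. The oxetan-2-one closes by 4-exo-trig acyl substitution. C4 is controlled by 1,3-induction from the C6 chlorine: in the conformer where the C6–Cl and C=O dipoles oppose each other, attack on the open face should place the new C4–O bond anti to C6–Cl; C3 should come out trans to the C4 chain through the usual preference of this process, but it is erased in step 11. The step needs aldehyde-face selectivity and survival of the β-chloro aldehyde, and the polar, non-chelating C6–Cl bond and the base-free Lewis-acid medium are what should secure them.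

Step 11
Reactants: 16 (3S,4S)-4-[(2S,3S)-3-bromo-2,4-dichloro-3-methylbutyl]-3-methyloxetan-2-one
Product: 18 (3S,4S)-4-[(2S,3S)-3-bromo-2,4-dichloro-3-methylbutyl]-3-chloro-3-methyloxetan-2-one, via lithium enolate 17 (not isolated)
Conditions: LiN(iPr)2 (1.05 equiv), THF, −78 °C; then C2Cl6, −78 °C
Reagents that add atoms: hexachloroethane, ClC(Cl)(Cl)C(Cl)(Cl)Cl; lithium diisopropylamide, CC(C)N([Li])C(C)C (its lithium stays only in 17)
Why: this is electrophilic chlorination of a β-lactone enolate, which is stable at low temperature because the ring C4–O bond lies orthogonal to the enolate π system, and the planar enolate should be chlorinated on the face anti to the C4 side chain to give the C3 configuration that maps onto 3R of the target.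

Step 12
Reactants: 18 (3S,4S)-4-[(2S,3S)-3-bromo-2,4-dichloro-3-methylbutyl]-3-chloro-3-methyloxetan-2-one
Product: 19 (2R,3R,5S,6S)-3,6-dibromo-2,5,7-trichloro-2,6-dimethylheptanoic acid
Conditions: MgBr2·OEt2 (3 equiv), Et2O/CH2Cl2, 0 °C → rt; cold aq. HCl work-up
Reagents that add atoms: magnesium bromide diethyl etherate, Br[Mg]Br.CCOCC
Why: Lewis-acid-assisted SN2 opening of the β-lactone by bromide at C4 (alkyl–oxygen cleavage) inverts C4, with ring strain and the carboxylate leaving group compensating for the neopentyl position, while the flanking C–Cl bonds disfavour ionisation so that rearrangement should not compete.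

Step 13
Reactants: 19 (2R,3R,5S,6S)-3,6-dibromo-2,5,7-trichloro-2,6-dimethylheptanoic acid
Product: 21 (3R,4R,6S,7S)-4,7-dibromo-3,6,8-trichloro-1-diazo-3,7-dimethyloctan-2-one, via acid chloride 20 (not isolated)
Conditions: (COCl)2, DMF (cat.), CH2Cl2, 0 °C → rt; concentrate; CH2N2 (3 equiv), Et2O, 0 °C
Reagents that add atoms: diazomethane, C=[N+]=[N-]; oxalyl chloride, O=C(Cl)C(=O)Cl (its chlorine stays only in 20)
Why: base-free acid chloride formation followed by acylation of diazomethane (first stage of the Arndt–Eistert sequence) adds C1, with the excess diazomethane scavenging HCl and no epimerisable centre at the quaternary C3.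

Step 14
Reactants: 21 (3R,4R,6S,7S)-4,7-dibromo-3,6,8-trichloro-1-diazo-3,7-dimethyloctan-2-one
Product: 22 (3R,4R,6S,7S)-1,4,7-tribromo-3,6,8-trichloro-3,7-dimethyloctan-2-one
Conditions: HBr (48 % aq.), Et2O, 0 °C
Reagents that add atoms: hydrogen bromide, Br
Why: protonation of the diazoketone and displacement of N2 by bromide gives the halomethyl ketone, and bromide rather than chloride is placed at C1 so that the final ring closure at the primary carbon outruns displacement of the tertiary C3 chloride.

Step 15
Reactants: 22 (3R,4R,6S,7S)-1,4,7-tribromo-3,6,8-trichloro-3,7-dimethyloctan-2-one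
Product: 23 (2R,3R,4R,6S,7S)-1,4,7-tribromo-3,6,8-trichloro-3,7-dimethyloctan-2-ol
Conditions: (R)-1-methyl-3,3-diphenyltetrahydro-1H,3H-pyrrolo[1,2-c][1,3,2]oxazaborole (20 mol %), BH3·SMe2, THF, −20 °C; MeOH quench
Reagents that add atoms: none
Why: in this Corey–Bakshi–Shibata reduction the (R)-oxazaborolidine treats the quaternary C3 as the large group and delivers hydride to the face that the dipole-opposed conformer (C=O anti to C3–Cl, attack past CH3 rather than C4) also exposes, so catalyst and substrate control should be matched for the 2R bromohydrin.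

Step 16
Reactants: 23 (2R,3R,4R,6S,7S)-1,4,7-tribromo-3,6,8-trichloro-3,7-dimethyloctan-2-ol
Product: 24 (2S)-2-[(2R,3R,5S,6S)-3,6-dibromo-2,5,7-trichloro-6-methylheptan-2-yl]oxirane
Conditions: K2CO3, MeOH, 0 °C
Reagents that add atoms: none
Why: in this 3-exo-tet Williamson closure the C2 alkoxide displaces the primary C1 bromide, the best leaving group within reach, and the C2–O bond is not broken, so the configuration is retained and only the descriptor changes from R to S.

**Compound list**

1 | 3-[(tert-butyldimethylsilyl)oxy]propan-1-ol | CC(C)(C)[Si](C)(C)OCCCO | starting material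
2 | 3-[(tert-butyldimethylsilyl)oxy]propanal | CC(C)(C)[Si](C)(C)OCCC=O | intermediate
3 | methyl 2-[bis(2,2,2-trifluoroethoxy)phosphoryl]propanoate | COC(=O)C(C)P(=O)(OCC(F)(F)F)OCC(F)(F)F | starting material
4 | methyl (2Z)-5-[(tert-butyldimethylsilyl)oxy]-2-methylpent-2-enoate | COC(=O)/C(C)=C\CCO[Si](C)(C)C(C)(C)C | intermediate
5 | (2Z)-5-[(tert-butyldimethylsilyl)oxy]-2-methylpent-2-en-1-ol | OC/C(C)=C\CCO[Si](C)(C)C(C)(C)C | intermediate
6 | (2S,3S)-2-bromo-5-[(tert-butyldimethylsilyl)oxy]-3-chloro-2-methylpentan-1-ol | CC(C)(C)[Si](C)(C)OCC[C@H](Cl)[C@@](C)(Br)CO | intermediate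
7 | (2S,3S)-2-bromo-5-[(tert-butyldimethylsilyl)oxy]-3-chloro-2-methylpentyl trifluoromethanesulfonate | CC(C)(C)[Si](C)(C)OCC[C@H](Cl)[C@@](C)(Br)COS(=O)(=O)C(F)(F)F | intermediate (not isolated)
8 | tert-butyl{[(3S,4S)-4-bromo-3,5-dichloro-4-methylpentyl]oxy}dimethylsilane | CC(C)(C)[Si](C)(C)OCC[C@H](Cl)[C@@](C)(Br)CCl | intermediate
9 | (3S,4S)-4-bromo-3,5-dichloro-4-methylpentan-1-ol | OCC[C@H](Cl)[C@@](C)(Br)CCl | intermediate
10 | (3S,4S)-4-bromo-3,5-dichloro-4-methylpentanal | O=CC[C@H](Cl)[C@@](C)(Br)CCl | intermediate
11 | propanoyl chloride | CCC(Cl)=O | starting material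
12 | pyridine-2-thiol | Sc1ccccn1 | starting material
13 | S-(pyridin-2-yl) propanethioate | CCC(=O)Sc1ccccn1 | intermediate
14 | 2-({(1E)-1-[(tert-butyldimethylsilyl)oxy]prop-1-en-1-yl}sulfanyl)pyridine | C/C=C(\O[Si](C)(C)C(C)(C)C)Sc1ccccn1 | intermediate
15 | open-chain Mukaiyama adduct, (2S,3S,5S,6S) chain: dichlorozincate alkoxide at C4 of the target numbering, thioester carbonyl still O-silylated | C[C@@H]([C@@H](O[Zn-](Cl)Cl)C[C@H](Cl)[C@@](C)(Br)CCl)C(=[O+][Si](C)(C)C(C)(C)C)Sc1ccccn1 | intermediate (not isolated)
16 | (3S,4S)-4-[(2S,3S)-3-bromo-2,4-dichloro-3-methylbutyl]-3-methyloxetan-2-one | C[C@@H]1C(=O)O[C@H]1C[C@H](Cl)[C@@](C)(Br)CCl | intermediate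
17 | lithium (4S)-4-[(2S,3S)-3-bromo-2,4-dichloro-3-methylbutyl]-3-methyl-4H-oxet-2-olate | CC1=C(O[Li])O[C@H]1C[C@H](Cl)[C@@](C)(Br)CCl | intermediate (not isolated)
18 | (3S,4S)-4-[(2S,3S)-3-bromo-2,4-dichloro-3-methylbutyl]-3-chloro-3-methyloxetan-2-one | C[C@@]1(Cl)C(=O)O[C@H]1C[C@H](Cl)[C@@](C)(Br)CCl | intermediate
19 | (2R,3R,5S,6S)-3,6-dibromo-2,5,7-trichloro-2,6-dimethylheptanoic acid | C[C@](Cl)([C@H](Br)C[C@H](Cl)[C@@](C)(Br)CCl)C(=O)O | intermediate
20 | (2R,3R,5S,6S)-3,6-dibromo-2,5,7-trichloro-2,6-dimethylheptanoyl chloride | C[C@](Cl)([C@H](Br)C[C@H](Cl)[C@@](C)(Br)CCl)C(Cl)=O | intermediate (not isolated)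
21 | (3R,4R,6S,7S)-4,7-dibromo-3,6,8-trichloro-1-diazo-3,7-dimethyloctan-2-one | C[C@](Cl)([C@H](Br)C[C@H](Cl)[C@@](C)(Br)CCl)C(=O)C=[N+]=[N-] | intermediate
22 | (3R,4R,6S,7S)-1,4,7-tribromo-3,6,8-trichloro-3,7-dimethyloctan-2-one | C[C@](Cl)([C@H](Br)C[C@H](Cl)[C@@](C)(Br)CCl)C(=O)CBr | intermediate
23 | (2R,3R,4R,6S,7S)-1,4,7-tribromo-3,6,8-trichloro-3,7-dimethyloctan-2-ol | C[C@](Cl)([C@H](Br)C[C@H](Cl)[C@@](C)(Br)CCl)[C@@H](O)CBr | intermediate
24 | (2S)-2-[(2R,3R,5S,6S)-3,6-dibromo-2,5,7-trichloro-6-methylheptan-2-yl]oxirane | C[C@](Cl)([C@H](Br)C[C@H](Cl)[C@@](C)(Br)CCl)[C@@H]1CO1 | target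

**Step count**

Total: 16 steps. Longest linear sequence: 14 steps (steps 1–7 and 10–16, from 1 to 24); the ketene acetal branch (steps 8–9) joins at step 10.

**Steps most likely to fail**

1. Step 12 (bromide opening of the lactone). Bromide may fail to invert the neopentyl C4 centre; the ring may instead open by ionisation with a shift of chlorine or methyl from C3, or the β-bromo carboxylate may fragment with loss of CO2 and bromide before acidification. The fallback sets out from 18 and activates the hydroxyl instead of relying on strain. Methanolic HCl (0 °C → rt) should open the ring at the acyl carbon, since C4 is hindered and electron-poor, to give methyl (2S,3S,5S,6S)-6-bromo-2,5,7-trichloro-3-hydroxy-2,6-dimethylheptanoate F1; base is avoided here because the C4 alkoxide would close onto the C3 chloride. Tf2O and 2,6-lutidine in CH2Cl2 at −78 °C would give methyl (2S,3S,5S,6S)-6-bromo-2,5,7-trichloro-2,6-dimethyl-3-{[(trifluoromethyl)sulfonyl]oxy}heptanoate F2, which Bu4NBr should displace with inversion to methyl (2R,3R,5S,6S)-3,6-dibromo-2,5,7-trichloro-2,6-dimethylheptanoate F3. Me3SnOH in 1,2-dichloroethane at 80 °C would then cleave the methyl ester, and the route is rejoined at 19.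

2. Step 10 (key step). The 1,3-induction by a β-chlorine may be weak or reversed, giving poor facial selectivity at C4, and the β-chloro aldehyde may lose HCl during the long reaction. The fallback sets out from 10 and replaces substrate control by catalyst control while forming the same two bonds and the same ring. An acyl halide–aldehyde cyclocondensation with propanoyl chloride 11 (O-trimethylsilylquinine or O-trimethylsilylquinidine, whichever gives 4S, 10 mol %, LiClO4, iPr2NEt, CH2Cl2/Et2O, −78 °C; the low temperature is meant to hold back amine-induced elimination) should give the cis lactone (3R,4S)-4-[(2S,3S)-3-bromo-2,4-dichloro-3-methylbutyl]-3-methyloxetan-2-one F4. Its deprotonation gives the same enolate 17, so the chlorination of step 11 brings the route back at 18.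

3. Step 11 (enolate chlorination). The lithium amide may dehydrohalogenate the polyhalogenated chain, the enolate may ring-open on warming, or chlorine may enter on the wrong face. The fallback sets out from 10 and 12 and brings the chlorine in with the nucleophile, so that no strong base meets the halogenated chain. 2-Chloropropanoyl chloride and 12 (Et3N, CH2Cl2, 0 °C) would give S-(pyridin-2-yl) 2-chloropropanethioate F5. LiN(SiMe3)2 and TBSCl (THF/DMF, −78 °C) would convert it into 2-({1-[(tert-butyldimethylsilyl)oxy]-2-chloroprop-1-en-1-yl}sulfanyl)pyridine F6. The ZnCl2-mediated aldol–lactonisation of F6 with 10 would then deliver 18 directly, probably together with its C3 epimer, which would have to be separated; the route is rejoined at 18.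

**Further compounds**

F1 | step 12 | methyl (2S,3S,5S,6S)-6-bromo-2,5,7-trichloro-3-hydroxy-2,6-dimethylheptanoate | COC(=O)[C@@](C)(Cl)[C@@H](O)C[C@H](Cl)[C@@](C)(Br)CCl
F2 | step 12 | methyl (2S,3S,5S,6S)-6-bromo-2,5,7-trichloro-2,6-dimethyl-3-{[(trifluoromethyl)sulfonyl]oxy}heptanoate | COC(=O)[C@@](C)(Cl)[C@@H](OS(=O)(=O)C(F)(F)F)C[C@H](Cl)[C@@](C)(Br)CCl
F3 | step 12 | methyl (2R,3R,5S,6S)-3,6-dibromo-2,5,7-trichloro-2,6-dimethylheptanoate | C[C@](Cl)([C@H](Br)C[C@H](Cl)[C@@](C)(Br)CCl)C(=O)OC
F4 | step 10 | (3R,4S)-4-[(2S,3S)-3-bromo-2,4-dichloro-3-methylbutyl]-3-methyloxetan-2-one | C[C@H]1C(=O)O[C@H]1C[C@H](Cl)[C@@](C)(Br)CCl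
F5 | step 11 | S-(pyridin-2-yl) 2-chloropropanethioate | CC(Cl)C(=O)Sc1ccccn1
F6 | step 11 | 2-({1-[(tert-butyldimethylsilyl)oxy]-2-chloroprop-1-en-1-yl}sulfanyl)pyridine | CC(Cl)=C(O[Si](C)(C)C(C)(C)C)Sc1ccccn1
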